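The route rests on disconnecting the tertiary O1–C7a bond of the lactone ring (benzofuranone numbering). On the cyclohexane ring of the target this bond and the C6 acyloxy oxygen sit on opposite faces, which is what rear-side opening of a C3a–C7a epoxide on the face of a C6 hydroxyl must give. In one operation the CH2CO2H arm on C3a opens that epoxide at C7a with inversion: the cis-fused five-membered lactone closes, C7a is fixed, and a C3a hydroxyl remains for later elimination to the C3–C3a double bond. The precursor is a cyclohexanol carrying a tetrasubstituted epoxide cis to its hydroxyl, with the acetic acid arm on the epoxide carbon beside the gem-dimethyl carbon.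

Key step: step 7

Remark: atom labels C2 to C7a follow benzofuranone numbering of the target; the carboxyl group is carried as a benzyl ester and freed by hydrogenolysis, because hydroxide on a β,γ-epoxy ester can open the epoxide by β-elimination with retention at C7a, which would lead to the 7a-epimer; the ring carbinol centre keeps its configuration throughout, and only its CIP label changes from R to S once the neighbouring ring carbon carries oxygen.

Step 1
Reactants: 1 (4R,6R)-actinol [(4R,6R)-4-hydroxy-2,2,6-trimethylcyclohexan-1-one]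
Product: 2 (4R,6R)-4-{[tert-butyl(dimethyl)silyl]oxy}-2,2,6-trimethylcyclohexan-1-one
Conditions: TBSCl, imidazole, DMF, rt
Reagents that add atoms: tert-butyldimethylsilyl chloride (TBSCl), CC(C)(C)[Si](C)(C)Cl
Why: Imidazole-promoted silylation of an unhindered secondary alcohol masks the hydroxyl against the strong base and the triflating agent of step 2 and touches no stereocentre.

Step 2
Reactants: 2 (4R,6R)-4-{[tert-butyl(dimethyl)silyl]oxy}-2,2,6-trimethylcyclohexan-1-one
Product: 4 (4R)-4-{[tert-butyl(dimethyl)silyl]oxy}-2,6,6-trimethylcyclohex-1-en-1-yl trifluoromethanesulfonate, via lithium enolate 3 (not isolated)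
Conditions: LiN(iPr)2, THF, −78 to 0 °C; then PhNTf2, 0 °C to rt
Reagents that add atoms: N-phenylbis(trifluoromethanesulfonimide) (PhNTf2), O=S(=O)(N(c1ccccc1)S(=O)(=O)C(F)(F)F)C(F)(F)F
Why: The ketone has a single α-hydrogen, on the methyl-bearing carbon, so deprotonation can only give the tetrasubstituted enolate, which PhNTf2 sulfonylates on oxygen (enol triflate formation); the methyl-bearing centre becomes sp2 and the carbinol centre is untouched.

Step 3
Reactants: 4 (4R)-4-{[tert-butyl(dimethyl)silyl]oxy}-2,6,6-trimethylcyclohex-1-en-1-yl trifluoromethanesulfonate; 5 benzyl bromoacetate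
Product: 7 benzyl 2-[(4R)-4-{[tert-butyl(dimethyl)silyl]oxy}-2,6,6-trimethylcyclohex-1-en-1-yl]acetate, via Reformatsky reagent 6 (not isolated)
Conditions: 5, Zn, TMSCl (cat.), THF, rt; then 4, Pd2(dba)3 (cat.), XPhos (cat.), THF, 65 °C
Reagents that add atoms: none
Why: Negishi-type coupling of the Reformatsky reagent BrZnCH2CO2Bn, in which zerovalent palladium inserts into the alkenyl C–OTf bond, the zinc ester enolate transmetalates and reductive elimination forms the ring C–CH2 bond at the position fixed by the triflate, is a known reaction class for alkenyl and aryl triflates and creates no stereocentre.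

Step 4
Reactants: 7 benzyl 2-[(4R)-4-{[tert-butyl(dimethyl)silyl]oxy}-2,6,6-trimethylcyclohex-1-en-1-yl]acetate
Product: 8 benzyl 2-[(4R)-4-hydroxy-2,6,6-trimethylcyclohex-1-en-1-yl]acetate
Conditions: HF·pyridine, THF, 0 °C to rt
Reagents that add atoms: none
Why: Fluoride-driven desilylation under mildly acidic conditions should free the homoallylic alcohol without moving the β,γ double bond into conjugation and without touching the benzyl ester or the stereocentre.

Step 5
Reactants: 8 benzyl 2-[(4R)-4-hydroxy-2,6,6-trimethylcyclohex-1-en-1-yl]acetate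
Product: 9 benzyl 2-[(1R,4S,6S)-4-hydroxy-2,2,6-trimethyl-7-oxabicyclo[4.1.0]heptan-1-yl]acetate (epoxide cis to the hydroxyl)
Conditions: VO(acac)2 (cat.), t-BuOOH, CH2Cl2, 0 °C to rt
Reagents that add atoms: tert-butyl hydroperoxide, CC(C)(C)OO
Why: In this vanadium-catalysed hydroxyl-directed epoxidation the homoallylic hydroxyl binds the vanadium alkylperoxide and, from a pseudoaxial position, passes the oxygen to the alkene face it occupies, so both epoxide stereocentres are set cis to the hydroxyl under neutral conditions that spare the ester.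

Step 6
Reactants: 9 benzyl 2-[(1R,4S,6S)-4-hydroxy-2,2,6-trimethyl-7-oxabicyclo[4.1.0]heptan-1-yl]acetate
Product: 10 2-[(1R,4S,6S)-4-hydroxy-2,2,6-trimethyl-7-oxabicyclo[4.1.0]heptan-1-yl]acetic acid
Conditions: H2 (1 atm), Pd/C, EtOAc, rt; filter, concentrate cold, use at once
Reagents that add atoms: none
Why: Hydrogenolysis of the benzyl ester frees the carboxylic acid under neutral conditions that a non-benzylic tetrasubstituted epoxide tolerates, so the β,γ-epoxy carbonyl unit never meets base and no stereocentre is affected; any 11 that forms already from the free acid is simply carried into step 7.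

Step 7
Reactants: 10 2-[(1R,4S,6S)-4-hydroxy-2,2,6-trimethyl-7-oxabicyclo[4.1.0]heptan-1-yl]acetic acid
Product: 11 (3aR,6S,7aR)-3a,6-dihydroxy-4,4,7a-trimethylhexahydro-1-benzofuran-2(3H)-one (cis-fused)
Conditions: CSA (cat.), CH2Cl2, 0 °C to rt
Reagents that add atoms: none
Why: Protonation of the epoxide oxygen weakens the C7a–O bond, and the carbonyl oxygen of the CH2CO2H arm bonds to C7a from the side opposite that bond; proton loss then gives the lactone and leaves the former epoxide oxygen as the C3a hydroxyl. The closest known reaction type is the acid-catalysed lactonisation of β,γ-epoxy carboxylic acids to β-hydroxy-γ-butyrolactones. The lactone ring closes in the 5-endo epoxide-opening mode, since the only alternative, 4-exo attack at C3a, would give a strained spiro β-lactone. C7a is inverted, so its configuration follows from the epoxide face set in step 5 by the C6 hydroxyl; because the arm hangs from C3a on the face away from the epoxide oxygen, it can bond to C7a only from that face whatever the degree of cation character, which makes the ring fusion cis and places O1 trans to the C6 oxygen. The step needs regioselectivity for C7a over C3a, secured by ring size and by the less crowded C7a, and chemoselectivity over the C6 hydroxyl and outside nucleophiles, secured because that hydroxyl lies on the epoxide face and cannot reach the rear side and because the medium holds only a non-nucleophilic sulfonic acid in CH2Cl2.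

Step 8
Reactants: 11 (3aR,6S,7aR)-3a,6-dihydroxy-4,4,7a-trimethylhexahydro-1-benzofuran-2(3H)-one; 12 palmitoyl chloride (hexadecanoyl chloride)
Product: 13 (3aR,6S,7aR)-3a-hydroxy-4,4,7a-trimethyl-2-oxooctahydro-1-benzofuran-6-yl hexadecanoate
Conditions: pyridine, DMAP (cat.), CH2Cl2, 0 °C to rt
Reagents that add atoms: none
Why: DMAP-catalysed esterification with the acid chloride should take only the secondary C6 hydroxyl, because the tertiary C3a hydroxyl is flanked by two fully substituted carbons; no stereocentre is touched.

Step 9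
Reactants: 13 (3aR,6S,7aR)-3a-hydroxy-4,4,7a-trimethyl-2-oxooctahydro-1-benzofuran-6-yl hexadecanoate
Product: 15 (−)-3-O-palmitoylloliolide [(6S,7aR)-4,4,7a-trimethyl-2-oxo-2,4,5,6,7,7a-hexahydro-1-benzofuran-6-yl hexadecanoate], via chlorosulfite ester 14 (not isolated)
Conditions: SOCl2, pyridine, 0 °C to rt
Reagents that add atoms: none
Why: The tertiary alcohol is turned into a chlorosulfite and pyridine removes an acidic C3 hydrogen next to the lactone carbonyl (dehydration by β-elimination); since C4 and C7a carry no hydrogen, the alkene can form only between C3 and C3a, giving the butenolide without touching C6 or C7a.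

Compound list
1 | (4R,6R)-actinol [(4R,6R)-4-hydroxy-2,2,6-trimethylcyclohexan-1-one] | O[C@H]1CC(C)(C)C(=O)[C@H](C)C1 | starting material
2 | (4R,6R)-4-{[tert-butyl(dimethyl)silyl]oxy}-2,2,6-trimethylcyclohexan-1-one | CC(C)(C)[Si](C)(C)O[C@H]1CC(C)(C)C(=O)[C@H](C)C1 | intermediate
3 | lithium (4R)-4-{[tert-butyl(dimethyl)silyl]oxy}-2,6,6-trimethylcyclohex-1-en-1-olate (lithium enolate) | CC(C)(C)[Si](C)(C)O[C@H]1CC(C)(C)C(O[Li])=C(C)C1 | intermediate (not isolated)
4 | (4R)-4-{[tert-butyl(dimethyl)silyl]oxy}-2,6,6-trimethylcyclohex-1-en-1-yl trifluoromethanesulfonate | CC(C)(C)[Si](C)(C)O[C@H]1CC(C)(C)C(OS(=O)(=O)C(F)(F)F)=C(C)C1 | intermediate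
5 | benzyl bromoacetate | BrCC(=O)OCc1ccccc1 | starting material
6 | bromo[2-(benzyloxy)-2-oxoethyl]zinc (Reformatsky reagent) | Br[Zn]CC(=O)OCc1ccccc1 | intermediate (not isolated)
7 | benzyl 2-[(4R)-4-{[tert-butyl(dimethyl)silyl]oxy}-2,6,6-trimethylcyclohex-1-en-1-yl]acetate | CC(C)(C)[Si](C)(C)O[C@H]1CC(C)(C)C(CC(=O)OCc2ccccc2)=C(C)C1 | intermediate
8 | benzyl 2-[(4R)-4-hydroxy-2,6,6-trimethylcyclohex-1-en-1-yl]acetate | O[C@H]1CC(C)(C)C(CC(=O)OCc2ccccc2)=C(C)C1 | intermediate
9 | benzyl 2-[(1R,4S,6S)-4-hydroxy-2,2,6-trimethyl-7-oxabicyclo[4.1.0]heptan-1-yl]acetate | O[C@H]1CC(C)(C)[C@@]2(CC(=O)OCc3ccccc3)O[C@@]2(C)C1 | intermediate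
10 | 2-[(1R,4S,6S)-4-hydroxy-2,2,6-trimethyl-7-oxabicyclo[4.1.0]heptan-1-yl]acetic acid | O[C@H]1CC(C)(C)[C@@]2(CC(=O)O)O[C@@]2(C)C1 | intermediate
11 | (3aR,6S,7aR)-3a,6-dihydroxy-4,4,7a-trimethylhexahydro-1-benzofuran-2(3H)-one | O[C@H]1CC(C)(C)[C@]2(O)CC(=O)O[C@]2(C)C1 | intermediate
12 | palmitoyl chloride (hexadecanoyl chloride) | CCCCCCCCCCCCCCCC(=O)Cl | starting material
13 | (3aR,6S,7aR)-3a-hydroxy-4,4,7a-trimethyl-2-oxooctahydro-1-benzofuran-6-yl hexadecanoate | CCCCCCCCCCCCCCCC(=O)O[C@H]1CC(C)(C)[C@]2(O)CC(=O)O[C@]2(C)C1 | intermediate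
14 | (3aR,6S,7aR)-3a-[(chlorosulfinyl)oxy]-4,4,7a-trimethyl-2-oxooctahydro-1-benzofuran-6-yl hexadecanoate (chlorosulfite ester) | CCCCCCCCCCCCCCCC(=O)O[C@H]1CC(C)(C)[C@]2(OS(=O)Cl)CC(=O)O[C@]2(C)C1 | intermediate (not isolated)
15 | (−)-3-O-palmitoylloliolide [(6S,7aR)-4,4,7a-trimethyl-2-oxo-2,4,5,6,7,7a-hexahydro-1-benzofuran-6-yl hexadecanoate] | CCCCCCCCCCCCCCCC(=O)O[C@H]1CC(C)(C)C2=CC(=O)O[C@]2(C)C1 | target

Total step count: 9.
Longest linear sequence: 9 steps, from 1 to 15; reagent 6 is made and used inside step 3, and 12 enters directly in step 8.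

Steps most likely to fail

Step 3. Oxidative addition and transmetalation at the crowded tetrasubstituted alkenyl triflate may be slow, so that protonation or self-condensation of the zinc enolate and reduction of the triflate outrun the coupling. The fallback sets out from 4 and builds the arm in two carbons plus oxidation instead of by enolate coupling. Stille coupling with tributyl(vinyl)stannane (Pd(PPh3)4, LiCl, THF, reflux) should give the diene tert-butyl{[(1R)-4-ethenyl-3,5,5-trimethylcyclohex-3-en-1-yl]oxy}dimethylsilane F1. Hydroboration of the terminal alkene with 9-BBN and oxidation (NaOH, H2O2) should give 2-[(4R)-4-{[tert-butyl(dimethyl)silyl]oxy}-2,6,6-trimethylcyclohex-1-en-1-yl]ethan-1-ol F2. Oxidation with Dess–Martin periodinane and then NaClO2, NaH2PO4 and 2-methyl-2-butene should give 2-[(4R)-4-{[tert-butyl(dimethyl)silyl]oxy}-2,6,6-trimethylcyclohex-1-en-1-yl]acetic acid F3. Benzylation (BnBr, K2CO3, DMF) comes back to the route at 7.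

Step 5. Oxygen delivery may show poor facial selectivity, or be slow, if the hydroxyl cannot take the pseudoaxial position needed for delivery because of the 1,3-interaction with the gem-dimethyl group on the crowded tetrasubstituted alkene.

Step 7. The protonated tetrasubstituted epoxide may leak into cation pathways that do not involve the carboxyl group (proton loss to an allylic alcohol, 1,2-shift to a ketone), or the β,γ-epoxy acid may fragment with loss of CO2 before the arm closes. The fallback sets out from 9, keeps the ester and closes the ring by acyl substitution instead of alkyl–oxygen bond formation. Hydrolytic anti opening of the epoxide at C7a (HClO4 cat., THF/H2O, 0 °C), which the ester carbonyl should assist, should give benzyl 2-[(1R,2R,4S)-1,2,4-trihydroxy-2,6,6-trimethylcyclohexyl]acetate F4. Lactonisation of this γ-hydroxy ester through the tertiary C7a hydroxyl (p-TsOH cat., toluene, 60 °C) comes back to the route at 11.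

Further compounds
F1 | step 3 | tert-butyl{[(1R)-4-ethenyl-3,5,5-trimethylcyclohex-3-en-1-yl]oxy}dimethylsilane | CC(C)(C)[Si](C)(C)O[C@H]1CC(C)(C)C(C=C)=C(C)C1
F2 | step 3 | 2-[(4R)-4-{[tert-butyl(dimethyl)silyl]oxy}-2,6,6-trimethylcyclohex-1-en-1-yl]ethan-1-ol | CC(C)(C)[Si](C)(C)O[C@H]1CC(C)(C)C(CCO)=C(C)C1
F3 | step 3 | 2-[(4R)-4-{[tert-butyl(dimethyl)silyl]oxy}-2,6,6-trimethylcyclohex-1-en-1-yl]acetic acid | CC(C)(C)[Si](C)(C)O[C@H]1CC(C)(C)C(CC(=O)O)=C(C)C1
F4 | step 7 | benzyl 2-[(1R,2R,4S)-1,2,4-trihydroxy-2,6,6-trimethylcyclohexyl]acetate | O[C@H]1CC(C)(C)[C@](O)(CC(=O)OCc2ccccc2)[C@](C)(O)C1
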